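**Plan**
- Retrosynthesis: the two benzyl ethers come off last. The lactone is cut at O1–C2 and C3–C4 (Meldrum's acid added to an o-quinone methide), C4–C1' goes back to an aryl Grignard reagent and C4–C4a to a formylation. The benzene ring is cut at C6–C7 and C5–C6.
- Enabling feature: the benzene ring C4a/C5/C6/C7/C8/C8a carries C5–CH3, C7–O and C8a–O in the same pattern as C6, C2 and C4 of 4-methoxy-6-methyl-2-pyranone, with C6 standing where the ring oxygen was. C6 is the methyl carbon of the pyranone that remains attached.
- Forward order: two molecules of that pyranone give the arylpyranone (benzene ring first). Then follow C7–O benzylation, C4a formylation, C8a–O demethylation and aryl addition; the lactone ring closes last, and hydrogenolysis ends the route.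
- Stereochemistry: the only stereocentre, C4 (R), is set when a chiral bifunctional squaramide directs Meldrum's acid to one face of the o-quinone methide. No later step touches it.

Key step: step 1

Assumption: the given SMILES is read as the (4R) enantiomer (CIP order C4a > 4-hydroxyphenyl > C3 > H; chroman-2-one numbering throughout). Which pseudo-enantiomer of the cinchona squaramide gives this sense is settled in a first run.

Step 1
Reactants: 1 4-methoxy-6-methyl-2H-pyran-2-one (two molecules)
Product: 3 6-(2-hydroxy-4-methoxy-6-methylphenyl)-4-methoxy-2H-pyran-2-one, via ring-opened enedione 2 (not isolated)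
Conditions: LiHMDS (0.55 equiv, added to 1), THF, −78 °C to rt; then 1 M HCl
Reagents that add atoms: none
Why: LiHMDS deprotonates the vinylogously acidic 6-methyl group of half of 1, and the lithium dienolate adds 1,2 to the lactone carbonyl of a neutral molecule (C6–C7 bond); this expels a methyl ketone enolate and gives 2, in which the alkene geometry kept from the ring holds the new ketone and the acetonyl arm cis. The doubly activated CH between pyranone and ketone then attacks the methyl ketone in a 6-(enolexo)-exo-trig aldol (C5–C6 bond), and loss of water with enolisation, completed by the acid quench, should give the phenol. The closest known reaction types are the biogenetic-type Claisen opening/aldol conversions of 2-pyranones into resorcinols, carbanion-induced pyranone-to-benzene ring transformations, and lateral lithiation/C-acylation of this pyranone. No stereocentre is formed. The selectivity needed is attack at C2 instead of conjugate attack at C4 or C6: the hard lithium ion bound to the lactone carbonyl favours it, the donor groups on C4 and C6 lower the electrophilicity of those positions, and proton exchange between donor and acceptor is degenerate because they are the same compound.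

Step 2
Reactants: 3 6-(2-hydroxy-4-methoxy-6-methylphenyl)-4-methoxy-2H-pyran-2-one
Product: 4 6-[2-(benzyloxy)-4-methoxy-6-methylphenyl]-4-methoxy-2H-pyran-2-one
Conditions: BnBr (1.2 equiv), K2CO3, DMF, rt to 40 °C
Reagents that add atoms: benzyl bromide, BrCc1ccccc1
Why: Williamson O-alkylation of the phenoxide, the only acidic site under carbonate, masks C7–OH as an ether that should survive the electrophilic, Lewis-acidic and organometallic steps ahead and keeps the ring electron-rich for formylation.

Step 3
Reactants: 4 6-[2-(benzyloxy)-4-methoxy-6-methylphenyl]-4-methoxy-2H-pyran-2-one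
Product: 5 4-(benzyloxy)-6-methoxy-3-(4-methoxy-2-oxo-2H-pyran-6-yl)-2-methylbenzaldehyde
Conditions: POCl3 (2 equiv), DMF, 0 to 60 °C; then H2O, rt
Reagents that add atoms: N,N-dimethylformamide, CN(C)C=O; water, O
Why: Vilsmeier–Haack formylation should attack C4a, which is para to the benzyloxy group and ortho to both the methoxy and the methyl group, the site that 3,5-dialkoxytoluenes favour over the carbon between the two oxygens, while the pyranone enol ether is deactivated by its lactone carbonyl.

Step 4
Reactants: 5 4-(benzyloxy)-6-methoxy-3-(4-methoxy-2-oxo-2H-pyran-6-yl)-2-methylbenzaldehyde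
Product: 6 4-(benzyloxy)-6-hydroxy-3-(4-methoxy-2-oxo-2H-pyran-6-yl)-2-methylbenzaldehyde
Conditions: MgI2 (2 equiv), toluene/Et2O, 60 °C; then H2O
Reagents that add atoms: none
Why: Chelation-controlled demethylation: magnesium held between the formyl oxygen and the ortho methoxy oxygen makes that methyl the only activated SN2 site for iodide, so the unchelated benzyl ether and the pyranone methyl ether should remain, as in magnesium halide cleavages of alkoxy groups ortho to aryl carbonyls.

Step 5
Reactants: 7 1-(benzyloxy)-4-bromobenzene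
Product: 8 [4-(benzyloxy)phenyl]magnesium bromide
Conditions: Mg turnings, I2 (cat.), THF, 40 °C
Reagents that add atoms: magnesium, [Mg]
Why: Grignard formation by insertion of magnesium into the aryl bromide, to which the benzyl aryl ether is inert.

Step 6
Reactants: 6 4-(benzyloxy)-6-hydroxy-3-(4-methoxy-2-oxo-2H-pyran-6-yl)-2-methylbenzaldehyde; 8 [4-(benzyloxy)phenyl]magnesium bromide (2.5 equiv)
Product: 9 rac-6-[6-(benzyloxy)-3-{[4-(benzyloxy)phenyl](hydroxy)methyl}-4-hydroxy-2-methylphenyl]-4-methoxy-2H-pyran-2-one
Conditions: THF, −78 to 0 °C; then H2O (pH 7 buffer); used crude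
Reagents that add atoms: none
Why: Grignard 1,2-addition to the aldehyde after the first equivalent has deprotonated the phenol; at low temperature the magnesium-chelated formyl group is far more electrophilic than the vinylogous-carbonate carbonyl of the pyranone, and the carbinol centre is deliberately made racemic because step 8 passes through a planar intermediate.

Step 7
Reactants: 9 rac-6-[6-(benzyloxy)-3-{[4-(benzyloxy)phenyl](hydroxy)methyl}-4-hydroxy-2-methylphenyl]-4-methoxy-2H-pyran-2-one
Product: 10 rac-6-[6-(benzyloxy)-3-{[4-(benzyloxy)phenyl](4-methylbenzenesulfonyl)methyl}-4-hydroxy-2-methylphenyl]-4-methoxy-2H-pyran-2-one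
Conditions: p-TolSO2H (1.5 equiv), CH2Cl2, rt
Reagents that add atoms: p-toluenesulfinic acid, Cc1ccc(cc1)S(=O)O
Why: Acid-promoted SN1 substitution of the doubly benzylic, oxygen-stabilised alcohol by the sulfur of the sulfinic acid gives the sulfone, the usual bench-stable precursor of an o-quinone methide.

Step 8
Reactants: 10 rac-6-[6-(benzyloxy)-3-{[4-(benzyloxy)phenyl](4-methylbenzenesulfonyl)methyl}-4-hydroxy-2-methylphenyl]-4-methoxy-2H-pyran-2-one; 11 Meldrum's acid (2,2-dimethyl-1,3-dioxane-4,6-dione)
Product: 15 (4R)-7-(benzyloxy)-4-[4-(benzyloxy)phenyl]-6-(4-methoxy-2-oxo-2H-pyran-6-yl)-5-methyl-3,4-dihydro-2H-chromen-2-one, via o-quinone methide 12 (not isolated), via Meldrum's acid adduct 13 (not isolated), via lactone acid 14 (not isolated)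
Conditions: quinine- or quinidine-derived 3,5-bis(trifluoromethyl)phenyl squaramide (10 mol %, the pseudo-enantiomer giving 4R), 5% aq. NaHCO3, CH2Cl2, 0 °C to rt; then p-TsOH·H2O (cat.), toluene, 90 °C; 1 M HCl wash
Reagents that add atoms: none
Why: Hydrogen carbonate eliminates sulfinate from 10 to give 12, whose carbonyl is hydrogen-bonded by the squaramide while the protonated quinuclidine delivers the Meldrum's acid enolate to one face of the exocyclic carbon (catalyst control, setting C4 as R in 13); the phenol then opens the dioxanedione with loss of acetone to 14 and heating with acid decarboxylates it, which is the known asymmetric Meldrum's acid/o-quinone methide route to 4-aryl-3,4-dihydrocoumarins and should tolerate the C5 methyl group because naphthol-derived quinone methides carry comparable peri crowding.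

Step 9
Reactants: 15 (4R)-7-(benzyloxy)-4-[4-(benzyloxy)phenyl]-6-(4-methoxy-2-oxo-2H-pyran-6-yl)-5-methyl-3,4-dihydro-2H-chromen-2-one
Product: 16 (4R)-7-hydroxy-4-(4-hydroxyphenyl)-6-(4-methoxy-2-oxo-2H-pyran-6-yl)-5-methyl-3,4-dihydro-2H-chromen-2-one
Conditions: H2 (1 atm), 10% Pd/C, EtOAc/THF, rt
Reagents that add atoms: none
Why: Hydrogenolysis of the two benzyl aryl ethers over palladium in a non-nucleophilic solvent keeps the aryl lactone closed and, at one atmosphere and room temperature, should leave the 4-methoxy-6-aryl-2-pyranone and the C4 stereocentre untouched.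

**Compound list**
1 | 4-methoxy-6-methyl-2H-pyran-2-one | COc1cc(C)oc(=O)c1 | starting material
2 | 4-methoxy-6-[(3E)-4-methoxy-2,6-dioxohept-3-en-1-yl]-2H-pyran-2-one | COc1cc(CC(=O)/C=C(/OC)CC(C)=O)oc(=O)c1 | intermediate
3 | 6-(2-hydroxy-4-methoxy-6-methylphenyl)-4-methoxy-2H-pyran-2-one | COc1cc(-c2c(O)cc(OC)cc2C)oc(=O)c1 | intermediate
4 | 6-[2-(benzyloxy)-4-methoxy-6-methylphenyl]-4-methoxy-2H-pyran-2-one | COc1cc(-c2c(OCc3ccccc3)cc(OC)cc2C)oc(=O)c1 | intermediate
5 | 4-(benzyloxy)-6-methoxy-3-(4-methoxy-2-oxo-2H-pyran-6-yl)-2-methylbenzaldehyde | COc1cc(-c2c(OCc3ccccc3)cc(OC)c(C=O)c2C)oc(=O)c1 | intermediate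
6 | 4-(benzyloxy)-6-hydroxy-3-(4-methoxy-2-oxo-2H-pyran-6-yl)-2-methylbenzaldehyde | COc1cc(-c2c(OCc3ccccc3)cc(O)c(C=O)c2C)oc(=O)c1 | intermediate
7 | 1-(benzyloxy)-4-bromobenzene | Brc1ccc(OCc2ccccc2)cc1 | starting material
8 | [4-(benzyloxy)phenyl]magnesium bromide | Br[Mg]c1ccc(OCc2ccccc2)cc1 | intermediate
9 | rac-6-[6-(benzyloxy)-3-{[4-(benzyloxy)phenyl](hydroxy)methyl}-4-hydroxy-2-methylphenyl]-4-methoxy-2H-pyran-2-one | COc1cc(-c2c(OCc3ccccc3)cc(O)c(C(O)c3ccc(OCc4ccccc4)cc3)c2C)oc(=O)c1 | intermediate
10 | rac-6-[6-(benzyloxy)-3-{[4-(benzyloxy)phenyl](4-methylbenzenesulfonyl)methyl}-4-hydroxy-2-methylphenyl]-4-methoxy-2H-pyran-2-one | COc1cc(-c2c(OCc3ccccc3)cc(O)c(C(c3ccc(OCc4ccccc4)cc3)S(=O)(=O)c3ccc(C)cc3)c2C)oc(=O)c1 | intermediate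
11 | Meldrum's acid (2,2-dimethyl-1,3-dioxane-4,6-dione) | CC1(C)OC(=O)CC(=O)O1 | starting material
12 | 6-{6-(benzyloxy)-3-[4-(benzyloxy)benzylidene]-2-methyl-4-oxocyclohexa-1,5-dien-1-yl}-4-methoxy-2H-pyran-2-one (o-quinone methide, alkene geometry not specified) | COc1cc(C2=C(C)C(=Cc3ccc(OCc4ccccc4)cc3)C(=O)C=C2OCc2ccccc2)oc(=O)c1 | intermediate
13 | 5-[(R)-{4-(benzyloxy)-6-hydroxy-3-(4-methoxy-2-oxo-2H-pyran-6-yl)-2-methylphenyl}{4-(benzyloxy)phenyl}methyl]-2,2-dimethyl-1,3-dioxane-4,6-dione | COc1cc(-c2c(OCc3ccccc3)cc(O)c([C@@H](c3ccc(OCc4ccccc4)cc3)C3C(=O)OC(C)(C)OC3=O)c2C)oc(=O)c1 | intermediate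
14 | (4R)-7-(benzyloxy)-4-[4-(benzyloxy)phenyl]-6-(4-methoxy-2-oxo-2H-pyran-6-yl)-5-methyl-2-oxo-3,4-dihydro-2H-chromene-3-carboxylic acid (C3 epimers) | COc1cc(-c2c(OCc3ccccc3)cc3c(c2C)[C@@H](c2ccc(OCc4ccccc4)cc2)C(C(=O)O)C(=O)O3)oc(=O)c1 | intermediate
15 | (4R)-7-(benzyloxy)-4-[4-(benzyloxy)phenyl]-6-(4-methoxy-2-oxo-2H-pyran-6-yl)-5-methyl-3,4-dihydro-2H-chromen-2-one | COc1cc(-c2c(OCc3ccccc3)cc3c(c2C)[C@@H](c2ccc(OCc4ccccc4)cc2)CC(=O)O3)oc(=O)c1 | intermediate
16 | (4R)-7-hydroxy-4-(4-hydroxyphenyl)-6-(4-methoxy-2-oxo-2H-pyran-6-yl)-5-methyl-3,4-dihydro-2H-chromen-2-one | COc1cc(-c2c(O)cc3c(c2C)[C@@H](c2ccc(O)cc2)CC(=O)O3)oc(=O)c1 | target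

**Step count**
Total: 9 steps. Longest linear sequence: 8 steps (1, 2, 3, 4, 6, 7, 8, 9); step 5 is a one-step side branch.

**Steps most likely to fail**

Step 1. The lithiated pyranone may attack C4 or C6 of its partner instead of the lactone carbonyl, or the more acidic acylation product may quench the carbanion so that the reaction stalls and oligomers form. The fallback sets out from 1 and builds the same chain with separate acyl donors. Lithiated 1 (LiHMDS, 2 equiv, THF, −78 °C) is C-acylated with methyl (E)-3-methoxybut-2-enoate to give 4-methoxy-6-[(3E)-4-methoxy-2-oxopent-3-en-1-yl]-2H-pyran-2-one F1. The dianion of F1 (LDA, 2.2 equiv) is then acetylated at its terminal methyl group with N-methoxy-N-methylacetamide to give 2, and acid work-up closes 2 to 3, where the route is rejoined.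

Step 4. Discrimination between the three ether groups may be lost: iodide may also dealkylate the pyranone methyl ether or the benzyl ether, or the hindered chelate may not react. The fallback sets out from 5 and gives up the discrimination on the arene. BCl3 (4 equiv, CH2Cl2, −78 to 0 °C) removes both the chelated methyl group and the benzyl group to give 4,6-dihydroxy-3-(4-methoxy-2-oxo-2H-pyran-6-yl)-2-methylbenzaldehyde F2. BnBr (1.05 equiv), KHCO3, MeCN, 60 °C should then alkylate only the hydroxyl para to the formyl group, which is the more acidic one and is not held in the hydrogen bond to the aldehyde; this returns to the route at 6.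

Step 8. Facial control may be poor, or the enantiomeric purity may erode through reversible conjugate addition, because the o-quinone methide is strongly donor-stabilised and flanked by the C5 methyl group. The fallback sets out from 6 and sets C4 by metal catalysis. Wittig olefination/lactonisation with ethyl (triphenylphosphoranylidene)acetate in hot N,N-diethylaniline gives 7-(benzyloxy)-6-(4-methoxy-2-oxo-2H-pyran-6-yl)-5-methyl-2H-chromen-2-one F3. Hayashi–Miyaura conjugate addition of 4-(benzyloxy)phenylboronic acid (Rh(acac)(C2H4)2, (R)- or (S)-SEGPHOS, dioxane/H2O, 60 °C) then returns to the route at 15.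

**Further compounds**
F1 | step 1 | 4-methoxy-6-[(3E)-4-methoxy-2-oxopent-3-en-1-yl]-2H-pyran-2-one | COc1cc(CC(=O)/C=C(\C)OC)oc(=O)c1
F2 | step 4 | 4,6-dihydroxy-3-(4-methoxy-2-oxo-2H-pyran-6-yl)-2-methylbenzaldehyde | COc1cc(-c2c(O)cc(O)c(C=O)c2C)oc(=O)c1
F3 | step 8 | 7-(benzyloxy)-6-(4-methoxy-2-oxo-2H-pyran-6-yl)-5-methyl-2H-chromen-2-one | COc1cc(-c2c(OCc3ccccc3)cc3OC(=O)C=Cc3c2C)oc(=O)c1
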